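## Retrosynthetic overview

1. Target ⇒ eudesm-3-en-6β-yl (E)-cinnamate: C3–O and C4–O come last, by epoxidation and trans-diaxial hydrolysis; the cinnamate comes from the 6β-ol, acryloyl chloride and iodobenzene (acylation, then Heck).
2. trans-Eudesm-3-en-6β-ol ⇒ cis-fused eudesm-3-en-6-one: C5 is reset through the dienolate and C6 is set by α-face hydride.
3. Ring B ⇒ key one-carbon ring expansion of a cis-hydrindenone with 1-diazo-2-methylpropane (the ring CH2 shifts from the carbonyl carbon to the new C7, which brings in the isopropyl group).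
4. Ring A ⇒ Au-catalysed 6-endo closure of a silyl enol ether made by asymmetric conjugate addition of a pent-3-ynyl Grignard reagent to 3-methylcyclopentenone (sets C10).
5. Ring order: cyclopentenone (bought) → ring A annulated onto it → five-membered ring expanded to ring B.

Assumption: 5-bromopent-2-yne is taken as a catalogue compound; locants in the text use eudesmane numbering (C10 angular-methyl carbon, C5 ring-fusion CH, C4 methyl-bearing carbon of ring A, C6 ester carbon, C7 isopropyl carbon; β = face of the C10 methyl).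

## Route

Step 1
Reactants: 1 3-methylcyclopent-2-en-1-one; 2 5-bromopent-2-yne
Product: 5 (R)-tert-butyldimethyl{[3-methyl-3-(pent-3-yn-1-yl)cyclopent-1-en-1-yl]oxy}silane, via pent-3-yn-1-ylmagnesium bromide 3 (not isolated), via bromomagnesium enolate 4 (not isolated)
Conditions: 2, Mg, Et2O, rt; then Cu(OTf)2 (3 mol %), chiral C2-symmetric imidazolinium salt (NHC precursor, 4 mol %, enantiomer that gives the R centre), 1 added slowly, Et2O, −30 °C; then TBSOTf, −30 → 0 °C
Reagents that add atoms: tert-butyldimethylsilyl trifluoromethanesulfonate, CC(C)(C)[Si](C)(C)OS(=O)(=O)C(F)(F)F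
Why: Cu–NHC-catalysed asymmetric conjugate addition of a Grignard reagent to a β-methyl enone, in which the chiral ligand selects the enone face and so sets the quaternary C10 centre (R), and the regiodefined magnesium enolate is O-silylated to fix the enol ether towards C5.

Step 2
Reactants: 5 (R)-tert-butyldimethyl{[3-methyl-3-(pent-3-yn-1-yl)cyclopent-1-en-1-yl]oxy}silane
Product: 6 (3aR,7aS)-3a,7-dimethyl-2,3,3a,4,5,7a-hexahydro-1H-inden-1-one (cis-fused)
Conditions: (Me4-t-BuXPhos)AuNTf2 (3 mol %), CH2Cl2, H2O (1.5 equiv), 0 °C → rt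
Reagents that add atoms: none
Why: Au(I) π-activation of the methyl-capped alkyne and 6-endo-dig attack by the enol ether carbon (Conia-ene-type carbocyclisation, the endo mode favoured by the bulky biaryl phosphine) forms C4–C5 and the Δ3 alkene; the three-atom tether can only reach the face of C5 on its own side, so the new ring-fusion hydrogen is cis to the angular methyl.

Step 3
Reactants: 7 2-methylpropanal
Product: 9 1-diazo-2-methylpropane, via (2-methylpropylidene)hydrazine 8 (not isolated)
Conditions: N2H4·H2O (5 equiv), Et2O, 0 °C, dried over KOH; then DMSO, (COCl)2, Et3N, THF, −78 °C; cold filtration, solution titrated and used at once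
Reagents that add atoms: hydrazine (as hydrate), NN
Why: hydrazone formation followed by dehydrogenation with activated DMSO (Swern-type hydrazone oxidation) gives the non-stabilised diazoalkane at −78 °C as a salt-free solution.

Step 4
Reactants: 6 (3aR,7aS)-3a,7-dimethyl-2,3,3a,4,5,7a-hexahydro-1H-inden-1-one; 9 1-diazo-2-methylpropane
Product: 10 (2S,4aR,8aS)-4a,8-dimethyl-2-(propan-2-yl)-3,4,4a,5,6,8a-hexahydronaphthalen-1(2H)-one (cis-fused eudesm-3-en-6-one)
Conditions: Sc(OTf)3 (10 mol %), chiral N,N′-dioxide ligand (pipecolic-acid-derived, 2,6-diisopropylanilide arms, 12 mol %, enantiomer chosen by screening), toluene/CH2Cl2, −78 → −40 °C, 9 (1.6 equiv) added over 2 h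
Reagents that add atoms: none
Why: Proposed new method: ligand-controlled, diastereoselective Sc(III)-catalysed insertion of a non-stabilised α-branched alkyl diazomethane into an α-tertiary β,γ-unsaturated cis-hydrindanone; the diazo carbon adds to the Sc-bound carbonyl on the convex face, the unhindered CH2–C(O) bond (not the allylic ring-fusion methine) lies anti to the C–N2+ bond and shifts 1,2 with loss of N2 (Tiffeneau–Demjanov-type ring expansion), and the chiral pocket fixes which face of the diazo carbon bonds and so sets C7 (S) under non-enolising conditions; the closest known chemistry is the Sc(OTf)3-catalysed homologation of cycloalkanones with aryl- and alkyl-diazomethanes and its enantioselective versions with aryldiazomethanes and α-diazo esters.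

Step 5
Reactants: 10 (2S,4aR,8aS)-4a,8-dimethyl-2-(propan-2-yl)-3,4,4a,5,6,8a-hexahydronaphthalen-1(2H)-one
Product: 13 (1R,2S,4aR,8aR)-4a,8-dimethyl-2-(propan-2-yl)-1,2,3,4,4a,5,6,8a-octahydronaphthalen-1-ol (eudesm-3-en-6β-ol), via potassium dienolate 11 (not isolated), via trans-fused enone 12 (not isolated)
Conditions: KHMDS (1.1 equiv), THF, −78 → −40 °C; AcOH (1.2 equiv), −78 °C; then NaBH4 (3 equiv), MeOH, −78 → −10 °C
Reagents that add atoms: none
Why: removal of the doubly activated C5–H gives the extended dienolate without touching C7, kinetic α-protonation anti to the angular methyl (deconjugative dienolate protonation) gives the trans-fused β,γ-enone, and borohydride reduces it in the same flask before it can conjugate, hydride entering from the α face because the axial C10 methyl blocks the β face, which gives the axial 6β-alcohol.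

Step 6
Reactants: 13 (1R,2S,4aR,8aR)-4a,8-dimethyl-2-(propan-2-yl)-1,2,3,4,4a,5,6,8a-octahydronaphthalen-1-ol; 14 prop-2-enoyl chloride; 15 iodobenzene
Product: 17 (1R,2S,4aR,8aR)-4a,8-dimethyl-2-(propan-2-yl)-1,2,3,4,4a,5,6,8a-octahydronaphthalen-1-yl (2E)-3-phenylprop-2-enoate, via acrylate ester 16 (not isolated)
Conditions: 14 (1.5 equiv), Et3N, DMAP (10 mol %), MeCN, 0 °C → rt; then 15 (3 equiv), Pd(OAc)2 (5 mol %), P(o-tol)3 (10 mol %), Et3N, 80 °C
Reagents that add atoms: none
Why: the small acryloyl chloride acylates the hindered axial alcohol, and a Mizoroki–Heck arylation of the acrylate with iodobenzene in the same pot gives the (E)-cinnamate (syn insertion, syn β-hydride elimination), the trisubstituted ring alkene being inert.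

Step 7
Reactants: 17 (1R,2S,4aR,8aR)-4a,8-dimethyl-2-(propan-2-yl)-1,2,3,4,4a,5,6,8a-octahydronaphthalen-1-yl (2E)-3-phenylprop-2-enoate
Product: 19 (1R,2S,4aS,7R,8R,8aS)-7,8-dihydroxy-4a,8-dimethyl-2-(propan-2-yl)decahydronaphthalen-1-yl (2E)-3-phenylprop-2-enoate, via 3α,4α-epoxide 18 (not isolated)
Conditions: m-CPBA (1.2 equiv), NaHCO3, CH2Cl2, 0 °C; solvent exchanged to THF/H2O (3:1), HClO4 (10 mol %), 0 °C → rt
Reagents that add atoms: m-CPBA, OOC(=O)c1cccc(Cl)c1; water, O
Why: Prilezhaev epoxidation takes the electron-rich ring alkene (not the cinnamate) from the α face, away from the C10 methyl and the 6β-ester, and acid-catalysed trans-diaxial (Fürst–Plattner) opening by water at the tertiary C4 from the β face gives the 3α,4β-diol; any β-epoxide opens diaxially at C3 to the same diol.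

## Compound list

1 | 3-methylcyclopent-2-en-1-one | CC1=CC(=O)CC1 | starting material
2 | 5-bromopent-2-yne | CC#CCCBr | starting material
3 | pent-3-yn-1-ylmagnesium bromide | CC#CCC[Mg]Br | intermediate
4 | bromomagnesium (R)-3-methyl-3-(pent-3-yn-1-yl)cyclopent-1-en-1-olate | CC#CCC[C@]1(C)CCC(O[Mg]Br)=C1 | intermediate
5 | (R)-tert-butyldimethyl{[3-methyl-3-(pent-3-yn-1-yl)cyclopent-1-en-1-yl]oxy}silane | CC#CCC[C@]1(C)CCC(O[Si](C)(C)C(C)(C)C)=C1 | intermediate
6 | (3aR,7aS)-3a,7-dimethyl-2,3,3a,4,5,7a-hexahydro-1H-inden-1-one (cis-fused) | C1C[C@@]2(C)CCC=C(C)[C@H]2C1=O | intermediate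
7 | 2-methylpropanal | CC(C)C=O | starting material
8 | (2-methylpropylidene)hydrazine | CC(C)C=NN | intermediate
9 | 1-diazo-2-methylpropane | CC(C)C=[N+]=[N-] | intermediate
10 | (2S,4aR,8aS)-4a,8-dimethyl-2-(propan-2-yl)-3,4,4a,5,6,8a-hexahydronaphthalen-1(2H)-one (cis-fused, 5β-H, 7β-isopropyl) | CC(C)[C@@H]1CC[C@@]2(C)CCC=C(C)[C@H]2C1=O | intermediate
11 | potassium (2S,4aR)-4a,8-dimethyl-2-(propan-2-yl)-2,3,4,4a,5,6-hexahydronaphthalen-1-olate | CC(C)[C@@H]1CC[C@@]2(C)CCC=C(C)C2=C1[O-].[K+] | intermediate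
12 | (2S,4aR,8aR)-4a,8-dimethyl-2-(propan-2-yl)-3,4,4a,5,6,8a-hexahydronaphthalen-1(2H)-one (trans-fused, 5α-H) | CC(C)[C@@H]1CC[C@@]2(C)CCC=C(C)[C@@H]2C1=O | intermediate
13 | (1R,2S,4aR,8aR)-4a,8-dimethyl-2-(propan-2-yl)-1,2,3,4,4a,5,6,8a-octahydronaphthalen-1-ol (eudesm-3-en-6β-ol) | CC(C)[C@@H]1CC[C@@]2(C)CCC=C(C)[C@@H]2[C@@H]1O | intermediate
14 | prop-2-enoyl chloride | C=CC(Cl)=O | starting material
15 | iodobenzene | Ic1ccccc1 | starting material
16 | (1R,2S,4aR,8aR)-4a,8-dimethyl-2-(propan-2-yl)-1,2,3,4,4a,5,6,8a-octahydronaphthalen-1-yl prop-2-enoate | CC(C)[C@@H]1CC[C@@]2(C)CCC=C(C)[C@@H]2[C@@H]1OC(=O)C=C | intermediate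
17 | (1R,2S,4aR,8aR)-4a,8-dimethyl-2-(propan-2-yl)-1,2,3,4,4a,5,6,8a-octahydronaphthalen-1-yl (2E)-3-phenylprop-2-enoate | CC(C)[C@@H]1CC[C@@]2(C)CCC=C(C)[C@@H]2[C@@H]1OC(=O)/C=C/c1ccccc1 | intermediate
18 | 3α,4α-epoxyeudesman-6β-yl (E)-cinnamate (epoxide oxygen on the face opposite the C10 methyl) | CC(C)[C@@H]1CC[C@@]2(C)CC[C@H]3O[C@@]3(C)[C@@H]2[C@@H]1OC(=O)/C=C/c1ccccc1 | intermediate
19 | (1R,2S,4aS,7R,8R,8aS)-7,8-dihydroxy-4a,8-dimethyl-2-(propan-2-yl)decahydronaphthalen-1-yl (2E)-3-phenylprop-2-enoate (3α,4β-dihydroxyeudesman-6β-yl cinnamate) | CC(C)[C@@H]1CC[C@@]2(C)CC[C@@H](O)[C@](C)(O)[C@@H]2[C@@H]1OC(=O)/C=C/c1ccccc1 | target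

## Step count and risks

Total: 7 steps. Longest linear sequence: 6 steps (steps 1, 2, 4, 5, 6, 7); step 3 is a one-step branch that supplies the diazoalkane.

The three steps most likely to fail are steps 4, 2 and 5.

Step 4 (the proposed new ring expansion) may give the right regiochemistry but poor ligand control of C7. The fallback sets out from 6 (with 9) and uses only known chemistry. The established ligand-free Sc(OTf)3-catalysed homologation of cycloalkanones with alkyl diazomethanes should still give methylene migration. It would give 10 mixed with its C7 epimer (2R,4aR,8aS)-4a,8-dimethyl-2-(propan-2-yl)-3,4,4a,5,6,8a-hexahydronaphthalen-1(2H)-one F1. Brief treatment with DBU (or NaOMe in MeOH) then moves the ring alkene into conjugation and equilibrates C7 at the ketone stage. This gives (2S,4aR)-4a,8-dimethyl-2-(propan-2-yl)-3,4,4a,5,6,7-hexahydronaphthalen-1(2H)-one F2 with the equatorial isopropyl group as the major, separable epimer. γ-Deprotonation of F2 with KOt-Bu in THF/t-BuOH gives the potassium dienolate 11, and the route is rejoined there inside step 5.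

Step 2 may close 5-exo to an ethylidene diquinane instead of 6-endo. The fallback sets out from 1 and builds ring A by a classical conjugate addition and aldol condensation.
- 2-(3-Chloropropyl)-2-methyl-1,3-dioxolane F3 (the ethylene ketal of 5-chloropentan-2-one, seven non-hydrogen atoms without the protecting group) is converted with Mg in THF into [3-(2-methyl-1,3-dioxolan-2-yl)propyl]magnesium chloride F4.
- F4 is added to 1 with the same Cu–NHC catalyst. The chloromagnesium enolate, chloromagnesium (R)-3-methyl-3-[3-(2-methyl-1,3-dioxolan-2-yl)propyl]cyclopent-1-en-1-olate F5, is protonated on work-up to (R)-3-methyl-3-[3-(2-methyl-1,3-dioxolan-2-yl)propyl]cyclopentan-1-one F6.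
- Aqueous HCl in THF frees (R)-3-methyl-3-(4-oxopentyl)cyclopentan-1-one F7. KOH in MeOH then closes and dehydrates it to the conjugated enone (R)-3a,7-dimethyl-2,3,3a,4,5,6-hexahydro-1H-inden-1-one F8.
- KOt-Bu in THF gives potassium (R)-3a,7-dimethyl-3,3a,4,5-tetrahydro-2H-inden-1-olate F9. A cold AcOH quench protonates it at the α-carbon and the route is rejoined at 6.
- Any ring-fusion epimer formed beside 6, (3aR,7aR)-3a,7-dimethyl-2,3,3a,4,5,7a-hexahydro-1H-inden-1-one F10, can be carried along, because that centre is made planar again in step 5 and F10 would give 12 directly on ring expansion.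

Step 5 may leak to the conjugated enone before reduction, or C7 may erode under the strong base. The fallback sets out from 10 and avoids strong base. Acid-catalysed enol acetylation (isopropenyl acetate, TsOH, reflux) gives (2S,4aR)-4a,8-dimethyl-2-(propan-2-yl)-2,3,4,4a,5,6-hexahydronaphthalen-1-yl acetate F11, which can be purified. NaBH4 in EtOH/THF at 0 °C (the classical deconjugative reduction of dienyl acetates) cleaves the acetate to sodium (2S,4aR)-4a,8-dimethyl-2-(propan-2-yl)-2,3,4,4a,5,6-hexahydronaphthalen-1-olate F12. The solvent protonates F12 at C5 to give 12 in the presence of the hydride, which reduces it at once, and the route is rejoined at 13.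

Further compounds

F1 | step 4 | (2R,4aR,8aS)-4a,8-dimethyl-2-(propan-2-yl)-3,4,4a,5,6,8a-hexahydronaphthalen-1(2H)-one | CC(C)[C@H]1CC[C@@]2(C)CCC=C(C)[C@H]2C1=O
F2 | step 4 | (2S,4aR)-4a,8-dimethyl-2-(propan-2-yl)-3,4,4a,5,6,7-hexahydronaphthalen-1(2H)-one | CC(C)[C@@H]1CC[C@@]2(C)CCCC(C)=C2C1=O
F3 | step 2 | 2-(3-chloropropyl)-2-methyl-1,3-dioxolane (bought) | CC1(CCCCl)OCCO1
F4 | step 2 | [3-(2-methyl-1,3-dioxolan-2-yl)propyl]magnesium chloride | CC1(CCC[Mg]Cl)OCCO1
F5 | step 2 | chloromagnesium (R)-3-methyl-3-[3-(2-methyl-1,3-dioxolan-2-yl)propyl]cyclopent-1-en-1-olate | CC1(CCC[C@]2(C)CCC(O[Mg]Cl)=C2)OCCO1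
F6 | step 2 | (R)-3-methyl-3-[3-(2-methyl-1,3-dioxolan-2-yl)propyl]cyclopentan-1-one | O=C1CC[C@@](C)(CCCC2(C)OCCO2)C1
F7 | step 2 | (R)-3-methyl-3-(4-oxopentyl)cyclopentan-1-one | CC(=O)CCC[C@]1(C)CCC(=O)C1
F8 | step 2 | (R)-3a,7-dimethyl-2,3,3a,4,5,6-hexahydro-1H-inden-1-one | CC1=C2C(=O)CC[C@@]2(C)CCC1
F9 | step 2 | potassium (R)-3a,7-dimethyl-3,3a,4,5-tetrahydro-2H-inden-1-olate | CC1=CCC[C@]2(C)CCC([O-])=C12.[K+]
F10 | step 2 | (3aR,7aR)-3a,7-dimethyl-2,3,3a,4,5,7a-hexahydro-1H-inden-1-one | C1C[C@@]2(C)CCC=C(C)[C@@H]2C1=O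
F11 | step 5 | (2S,4aR)-4a,8-dimethyl-2-(propan-2-yl)-2,3,4,4a,5,6-hexahydronaphthalen-1-yl acetate | CC(C)[C@@H]1CC[C@@]2(C)CCC=C(C)C2=C1OC(C)=O
F12 | step 5 | sodium (2S,4aR)-4a,8-dimethyl-2-(propan-2-yl)-2,3,4,4a,5,6-hexahydronaphthalen-1-olate | CC(C)[C@@H]1CC[C@@]2(C)CCC=C(C)C2=C1[O-].[Na+]
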